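Start with the quarrel. Three flasks of Q take up J from a held gas G, and they differ in temperature.

| setting | south | east | north-east |
|---|---|---|---|
| Q | 0.0050 M | 0.0050 M | 0.0050 M |
| G | 1.1 mM (held) | 1.1 mM (held) | 1.1 mM (held) |
| temperature | 50 °C | 80 °C | 20 °C |
| time | 2.5 min | 2.5 min | 2.5 min |

    2 Q → Q2 (k1 = 43 M⁻¹ s⁻¹, Ea1 = 45.0 kJ mol⁻¹)
    Q + J → Q.J (k2 = 130 M⁻¹ s⁻¹, Ea2 = 50.0 kJ mol⁻¹)
    G ⇌ J, rate k3*(csat - [J]) (k3 = 14 s⁻¹, csat = 1.1 mM)
    Q → X (k4 = 0.081 s⁻¹, Ea4 = 89.0 kJ mol⁻¹)
    (constants at 50 °C)

- percent here means Q units held: one Q2 counts as two
- a step written with two of one species runs at k times the square of its concentration and takes two of it each time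
- at the start none of J is dissolved
- constants are those at 50 °C; use the activation energies for any other temperature

- the flask that comes out highest in amount of Q.J, in percent of the Q charged, or "all alike" when all lie within 1.5 percentage points (south / east / north-east / all alike)
- Q.J at the end, in percent of the Q charged, south
- Q.J at the end, in percent of the Q charged, east
- Q.J at the end, in percent of the Q charged, north-east

Ana says heat helps. From north-east to east the step to Q.J speeds up by a factor 33, and the step to Q2 by 23, so the first step gains on the second. From this she expects Q.J to gain on Q2. She picks east.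

Ben says heat hurts. The step to X has an activation energy 39.0 kJ mol⁻¹ above the step to Q.J, and it speeds up by 490. So the step to X gains 15.2-fold on the step to Q.J, while the step to Q.J gains 1.42-fold on the step to Q2. That first gain is larger than the second. He picks north-east.

I side with Ben, and I can reckon south, where the constants stand as given. J dissolves at 14 s⁻¹, and Q uses it at 0.650 s⁻¹ at the start, far slower than that. So [J] stays near csat, and the step to Q.J is pseudo-first-order in Q, with c = 0.143 s⁻¹. Adding the loss to X gives s = 0.224 s⁻¹. The pair step takes each Q at a·x, where x is the fraction of Q left and a = 0.430 s⁻¹. Of each Q lost, the fraction c/(s + a·x) becomes Q.J. Integrated over x, this gives (c/a) ln(1 + a/s) = 35.6 %. Call this the pinned-J share: the part of the charged Q that ends as Q.J while [J] stands at csat.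

The time 4.46 s is far shorter than the run, so the run should not cut south short. But [J] starts at none and fills in about 0.0714 s, so I expect the share to run slightly high. For east and north-east I carry Ben's direction and no number.

The forecast gives north-east, with 34.5 % south, 20.2 % east and 38.9 % north-east, saying "Q.J peaks in the cold flask", and its south figure is lower than my 35.6 %.

The simulation gives north-east highest: 34.5 % south, 20.1 % east, 38.8 % north-east. Ana loses on Q.J. Q2 goes from 55.5 % north-east to 30.2 % east, while X goes from 5.01 % to 49.7 %. The ratio of Q.J to Q2 is 0.699 north-east and 0.666 east. In south my share stands 1.1 percentage points above the result, on the side I expected.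

Now take a further flask like south, with 0.0020 M of Q. There c and s stay, and a falls to 0.172 s⁻¹. The share of that flask becomes 47.4 %, higher than south's. Its simulation gives 46.5 %. In that flask Q.J holds more of the Q than Q2 does, with Q2 at 26.3 %.

(The constants used here are those of an exercise; no experiment stands behind them.)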